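Atom numbering (target carbons): ring C is C1–C2–C3–C9–C13, the cyclobutane is C3–C4–C8–C9, ring A is C4–C5–C6–C7–C8, the lactone is C9–O10–C11(=O)–C12=C13, and C14 is the CH2 on C12. "Top face" is the cyclobutane face carrying the C3 methyl, H4, H8 and O10; "bottom face" carries C2, C5, C7 and C13. A substituent on ring A or ring C is "outer" when it points away from the cleft between the two five-membered rings and "inner" when it points into it.

## Analysis of the target

Target 30 is a tetracyclic sesquiterpenoid lactone. Its cyclobutane is fused along C4–C8 to cyclopentane ring A and along C3–C9 to cyclopentane ring C, and a butenolide shares C9–C13 with ring C. It has seven stereocentres (C1, C3, C4, C5, C7, C8, C9) and the E double bond of the tiglate. Rings A and C both lie on the bottom face of the cyclobutane (cis-syn-cis), so the molecule is a bowl with a narrow cleft between the five-membered rings. The C5 acetate, the C7 hydroxyl and the C1 tiglate are outer; the C7 methyl is inner and points at trigonal C13. Sensitive features are three kinds of ester beside a free tertiary alcohol, a primary allylic acetate on an electron-poor alkene, a tiglate that accepts hydrogen atoms and nucleophiles, and a tertiary allylic C9–O bond on a strained ring, so strong acid or base must be avoided late. The hard parts are four contiguous cyclobutane stereocentres (C3 and C9 fully substituted and adjacent), the syn arrangement of the two five-membered rings, and a methyl group inside the cleft. The strategy rests on C9 being the only oxygenated cyclobutane carbon and lying between quaternary C3 and C8 of ring A. A C9 cyclobutanone fused to a C6=C7 cyclopentene is a bicyclo[3.2.0]hept-2-en-7-one, the photoisomer of a bicyclo[2.2.1]hept-5-en-2-one whose one-carbon bridge becomes oxygenated C5.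

## Retrosynthetic reasoning

C7–O is cut last. In 30 the hydroxyl is outer and the methyl inner, and a reagent can reach C7 only from outside the cleft. Oxygen, not carbon, must therefore be the group that arrives, which leads back to the exocyclic alkene 28 and a Markovnikov radical hydration in which the planar C7 radical is trapped on its outer face.

Alkene 28 comes from ketone 27 by methylenation. Ketone 27 comes from the bis-ether ketone 26 by turning both ether groups into acetates, at a point where neither an acid-labile exocyclic alkene nor a tertiary alcohol is present. Ketone 26 goes back through alcohol 25 to the ring A alkene of 23. C7 is oxygenated this late because a C7 ketone beside a C9 ketone would be a fragile 2-acylcyclobutanone; in 23 C9 is already a lactone carbon. The forward reaction is a syn hydroboration from the outer face, steered to C7 by the bulky cis ether on C5.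

The C1–O ester bond of 23 is cut with inversion to the C1-epimeric alcohol 21 and tiglic acid 22. Alcohol 21 comes from enedione 20, because a hydride can reach C1 only from the outer face and so leaves the hydroxyl inside. Substitution with inversion by 22 corrects C1 and installs the tiglate in one operation, while ring A is still a flat alkene and the cleft is least crowded.

The C12=C13 double bond of 20 is removed to give keto lactone 19. This is needed because C13 must be sp3 and acidic in the ring-forming step. The forward reaction is a ketone α,β-dehydrogenation that can go only towards C13–C12, since C3 is quaternary.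

In 19 the bonds C9–C13 and O10–C11 are cut, giving the open keto ester 16. Forward, the C13 enolate of the C1 ketone adds to the C9 cyclobutanone and the tertiary alkoxide closes the lactone on the ester. The C2 tether sits on the bottom face, so C13 must add to the bottom face of C9; this fixes C9 and makes the syn ring fusion.

The C1–C13 bond of 16 is cut to aldehyde 13 and acrylate 15 (Stetter reaction). Aldehyde 13 comes from keto ester 11 by full reduction to diol 12 and re-oxidation, because an ester cannot be reduced selectively beside a cyclobutanone. Acrylate 15 is the silyl ether of the commercial hydroxy ester 14.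

In 11 the C8–C9 bond is cut and C9 is re-attached to C6. This is the reverse of a photochemical 1,3-acyl shift and leads to norbornenone 10. The gain is that the four-membered ring, its cis fusion to ring A and the quaternary C3 come from a rigid bicycle in which every stereocentre is already fixed.

Norbornenone 10 is cut at the two exocyclic bonds of C3, to bromoacetate 8 and iodomethane 5 via the methyl ketone 7 and the parent ketone 4. Ketone 4 comes from alcohol 3, which an asymmetric hydroboration–oxidation makes from the meso diene 1.

## Alternatives that were turned down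

Alternative 1: Ring C is disconnected at C1–C13. Forward, the enol triflate at C13 of the spiro-butenolide aldehyde A1 is converted into a C13 nucleophile under Nozaki–Hiyama–Kishi conditions and adds to the C1 aldehyde to give the tetracyclic alcohol A2.
- For: the closure is mild and chemoselective, the butenolide double bond is already present, so no dehydrogenation is needed, and C1 arrives as a carbinol.
- On C1 this route is stronger than the chosen one: the aldehyde hydrogen, not its oxygen, should sit in the cleft during addition, so the natural outer hydroxyl could form directly without a reduction and an inversion.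
- Against: A1 already contains the cyclobutane, quaternary C3, the spiro centre C9 and ring A. The difficult part of the molecule is therefore left to unspecified earlier chemistry.
- Against: a β-triflyloxy butenolide is a vinylogous mixed anhydride and is prone to addition–elimination, and a tetrasubstituted electron-poor vinyl nucleophile adds slowly to an aldehyde held over a crowded face.
- In its place, the chosen route makes the four-membered ring and three of its stereocentres in one stereospecific step from a precursor reached in four steps.

Alternative 2: The C2–C3 and C4–C5 bonds are cut. Forward, the primary radical from iodide A3 adds to the methyl-bearing carbon of the cyclobutene and the resulting C4 radical closes ring A on the nitrile, giving ketone A4 after hydrolysis.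
- For: two rings, two C–C bonds and the quaternary C3 form in one operation, with C1, C7 and the butenolide already in place. In bond economy at the key step it is stronger than the chosen route.
- Against: A3 is a 3-methylcyclobutene with cis, fully elaborated arms on C8 and on a spiro-lactone C9, which is about as hard to make as the core itself.
- Against: the first closure must attack the more substituted alkene carbon. The second is a slow addition of a cyclobutyl radical to a nitrile, which competes with simple reduction, and the nitrogen-centred radical formed next to the strained ring can fragment it.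
- Against: C5 then still needs a stereoselective reduction.
- In its place, the chosen route takes ring A and the C5 oxygen ready-made from diene 1 and forms the cyclobutane stereospecifically.

Alternative 3: The cyclobutane is traced to a cyclopentanone. Forward, diazoketone A5 is photolysed in an alcohol; the diazo group is lost, C4 migrates from C7 to C8, and the acylating intermediate is captured as the methyl ester A6.
- For: ring contraction of this kind is dependable and irreversible, the migrating carbon keeps its configuration, and there is no photostationary state. In robustness and scalability of the ring-forming step it is stronger than the chosen photoisomerisation.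
- Against: A6 has no ring A. C5–C6, C6–C7 and the C7 carbinol must be built afterwards on a congested cyclobutane.
- Against: C8 is set by protonation of an ester enol and is epimerisable, so the cis relation of the C5 and C7 arms is not secured.
- Against: A5 needs a diquinane with adjacent quaternary C3 and C9 and a diazo transfer next to C9.
- In its place, the chosen route is shorter, has ring A from the start, and derives all cyclobutane stereocentres from one asymmetric hydroboration and one exo alkylation.

Key step: step 5

Remark on the chemistry: Ipc2BH is assumed to attack the exo face of the double bond anti to the ether and to select the alkene carbon in the sense known for norbornene, which calls for the reagent from (–)-α-pinene; if the sense were opposite, the antipodal reagent would be used.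

Remark on the chemistry: the target is taken as cis-syn-cis, as its SMILES requires, and all face assignments follow from that.

Step 1
Reactants: 1 7-tert-butoxynorbornadiene
Product: 3 7-tert-butoxybicyclo[2.2.1]hept-5-en-2-ol (hydroxyl exo; ether syn to C5=C6), via dialkylborane adduct 2 (not isolated)
Conditions: (+)-Ipc2BH, THF, –25 °C; then NaOH, H2O2, 0 °C → rt
Reagents that add atoms: hydrogen peroxide, OO
Why: Asymmetric hydroboration–oxidation of a strained cis-alkene; the bulky borane should add to the exo face of the double bond anti to the ether, because the tert-butoxy group shields the exo face of the other one. The chiral reagent chooses between the two enantiotopic alkene carbons, which fixes the absolute configuration of every later compound, and oxidation proceeds with retention.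

Step 2
Reactants: 3 7-tert-butoxybicyclo[2.2.1]hept-5-en-2-ol
Product: 4 7-tert-butoxybicyclo[2.2.1]hept-5-en-2-one (ether syn to C5=C6)
Conditions: Dess–Martin periodinane, CH2Cl2, rt
Reagents that add atoms: none
Why: Dess–Martin oxidation of a secondary alcohol under neutral conditions; the β,γ-unsaturated ketone cannot conjugate because its only α-CH on that side is a bridgehead.

Step 3
Reactants: 4 7-tert-butoxybicyclo[2.2.1]hept-5-en-2-one; 5 iodomethane
Product: 7 7-tert-butoxy-3-exo-methylbicyclo[2.2.1]hept-5-en-2-one, via lithium enolate 6 (not isolated)
Conditions: LiN(iPr)2, THF, –78 °C; MeI, –78 → 0 °C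
Reagents that add atoms: iodomethane 5, CI
Why: Enolate alkylation; only C3 can be deprotonated (the other α-carbon is a bridgehead) and the electrophile enters on the exo face. The configuration at C3 is erased again in step 4.

Step 4
Reactants: 7 7-tert-butoxy-3-exo-methylbicyclo[2.2.1]hept-5-en-2-one; 8 methyl bromoacetate
Product: 10 methyl 2-(7-tert-butoxy-3-methyl-2-oxobicyclo[2.2.1]hept-5-en-3-yl)acetate (acetate arm exo; methyl endo), via lithium enolate 9 (not isolated)
Conditions: LiN(iPr)2, THF, –78 °C; BrCH2CO2Me, DMPU, –78 → –20 °C
Reagents that add atoms: methyl bromoacetate 8, COC(=O)CBr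
Why: Alkylation of the tetrasubstituted enolate on its exo face, which is flanked only by H7 because the ether is on the alkene side of the bridge. The second electrophile therefore ends exo and the methyl endo, which sets the quaternary C3.

Step 5
Reactants: 10 methyl 2-(7-tert-butoxy-3-methyl-2-oxobicyclo[2.2.1]hept-5-en-3-yl)acetate
Product: 11 methyl 2-(4-tert-butoxy-6-methyl-7-oxobicyclo[3.2.0]hept-2-en-6-yl)acetate (cis-fused; arm on the bottom face; ether outer)
Conditions: hν (300 nm, Pyrex), degassed MeCN (0.01 M), rt, to about half conversion; recovered 10 recycled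
Reagents that add atoms: none
Why: Direct n→π* excitation of the β,γ-unsaturated ketone cleaves, from the singlet state, the bond between carbonyl carbon C9 and the allylic bridgehead (C6 in target numbering), giving an acyl–allyl radical pair that stays tethered through C3–C4. The acyl carbon recombines with the far allyl terminus C8, forming C8–C9 and moving the double bond to C6=C7; the closest known reaction type is the photochemical 1,3-acyl shift of bicyclo[2.2.1]hept-5-en-2-ones to bicyclo[3.2.0]hept-2-en-7-ones. The four-membered ring closes by radical-pair recombination, formally a suprafacial [1,3] shift in which the acyl carbon keeps all its substituents, and ring A is the five-membered ring of the norbornene that is retained. The one new stereocentre, C8, is controlled by the tether: the acyl carbon can return only to the face of the allyl unit it left, so the fusion is cis. C3, C4 and C5 are untouched, so the exo arm ends on the bottom face (syn to ring A), the methyl on the top face and the ether on the outer face of ring A. The step needs cleavage on the allylic and not the quaternary side of the ketone, which allyl stabilisation and carbonyl–alkene overlap secure, and the singlet 1,3-shift and not the triplet 1,2-shift, which the absence of a sensitiser secures. Filtered light and interruption at partial conversion hold back reversal, decarbonylation and ketene loss from the product.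

Step 6
Reactants: 11 methyl 2-(4-tert-butoxy-6-methyl-7-oxobicyclo[3.2.0]hept-2-en-6-yl)acetate
Product: 12 2-(4-tert-butoxy-7-hydroxy-6-methylbicyclo[3.2.0]hept-2-en-6-yl)ethanol
Conditions: LiAlH4, THF, 0 °C; H2O, aq. NaOH work-up
Reagents that add atoms: none
Why: Hydride reduction of ester and ketone together, chosen because an ester cannot be reduced selectively beside a cyclobutanone. The C9 carbinol configuration (hydride from the top face expected) is of no consequence.

Step 7
Reactants: 12 2-(4-tert-butoxy-7-hydroxy-6-methylbicyclo[3.2.0]hept-2-en-6-yl)ethanol
Product: 13 2-(4-tert-butoxy-6-methyl-7-oxobicyclo[3.2.0]hept-2-en-6-yl)acetaldehyde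
Conditions: Dess–Martin periodinane (2.5 equiv), CH2Cl2, rt
Reagents that add atoms: none
Why: Double Dess–Martin oxidation restores the cyclobutanone and gives the aldehyde under neutral conditions, so the keto aldehyde is not exposed to base.

Step 8
Reactants: 14 methyl 2-(hydroxymethyl)acrylate
Product: 15 methyl 2-[(tert-butyldimethylsilyloxy)methyl]acrylate
Conditions: TBSCl, imidazole, CH2Cl2, 0 °C → rt
Reagents that add atoms: tert-butyldimethylsilyl chloride, C[Si](C)(Cl)C(C)(C)C
Why: Silylation of a primary alcohol; a silyl ether is a poor leaving group, so the acrylate acts as a conjugate acceptor and not as an allylic electrophile in step 9.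

Step 9
Reactants: 13 2-(4-tert-butoxy-6-methyl-7-oxobicyclo[3.2.0]hept-2-en-6-yl)acetaldehyde; 15 methyl 2-[(tert-butyldimethylsilyloxy)methyl]acrylate
Product: 16 methyl 5-(4-tert-butoxy-6-methyl-7-oxobicyclo[3.2.0]hept-2-en-6-yl)-4-oxo-2-[(tert-butyldimethylsilyloxy)methyl]pentanoate (C12 epimers)
Conditions: 3-benzyl-5-(2-hydroxyethyl)-4-methylthiazolium chloride (20 mol%), Et3N (40 mol%), 1,4-dioxane, 70 °C
Reagents that add atoms: acrylate 15, C=C(CO[Si](C)(C)C(C)(C)C)C(=O)OC
Why: Stetter reaction; the carbene turns the unhindered aliphatic aldehyde into an acyl anion equivalent that adds to the CH2 terminus of the acrylate, forming C1–C13. α-Substituted acrylates are competent acceptors, and the cyclobutanone cannot be attacked intramolecularly because that would need a four-membered ring. C12 forms as a mixture, which does not matter because it becomes trigonal in step 11.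

Step 10
Reactants: 16 methyl 5-(4-tert-butoxy-6-methyl-7-oxobicyclo[3.2.0]hept-2-en-6-yl)-4-oxo-2-[(tert-butyldimethylsilyloxy)methyl]pentanoate
Product: 19 tetracyclic C1-keto γ-lactone (C9–O10 lactone; H13 inner; C12 epimers; C5 tert-butyl ether; C14 silyl ether; C6=C7), via lithium enolate 17 (not isolated), via lithium aldolate 18 (not isolated)
Conditions: LiN(SiMe3)2 (1.1 equiv), THF, –78 → 0 °C; then AcOH
Reagents that add atoms: none
Why: Intramolecular aldol addition of the C13 ketone enolate to the strained cyclobutanone (5-exo-trig) closes ring C, and 5-exo-trig lactonisation of the tertiary alkoxide on the methyl ester makes the sequence irreversible. The C2 tether lies on the bottom face, so C13 can add only to the bottom face of C9; this sets C9 with O10 on top and gives the syn ring fusion. C13 epimerises under the conditions to the configuration that allows the cis-fused lactone.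

Step 11
Reactants: 19 tetracyclic C1-keto γ-lactone
Product: 20 tetracyclic C1-oxo butenolide (C12=C13; C5 tert-butyl ether; C14 silyl ether; C6=C7)
Conditions: IBX (2.5 equiv), DMSO, 70 °C
Reagents that add atoms: none
Why: IBX α,β-dehydrogenation of a ketone; desaturation is possible only across C13–C12 because C3 is quaternary. Flattening C13 removes its hydrogen from the cleft, and the product alkene is conjugated with both carbonyls.

Step 12
Reactants: 20 tetracyclic C1-oxo butenolide
Product: 21 C1-epimeric allylic alcohol (C1 hydroxyl inner; C5 tert-butyl ether; C14 silyl ether; C6=C7)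
Conditions: NaBH4, CeCl3·7H2O, MeOH, –78 °C
Reagents that add atoms: none
Why: Luche 1,2-reduction of the enone carbonyl, which leaves the lactone alone. The inner face of C1 looks into the cleft towards ring A, so hydride should arrive on the outer face and place the hydroxyl inside, i.e. the C1 epimer of the natural configuration.

Step 13
Reactants: 21 C1-epimeric allylic alcohol; 22 tiglic acid
Product: 23 C1 tiglate of natural configuration (tiglate outer; C5 tert-butyl ether; C14 silyl ether; C6=C7)
Conditions: PPh3, DIAD, toluene, 0 °C → rt
Reagents that add atoms: tiglic acid 22, C/C=C(\C)C(=O)O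
Why: Mitsunobu esterification with inversion; the carboxylate attacks C1 from the open outer face, which corrects C1 and installs the tiglate at once. Allylic transposition is blocked because C12 is fully substituted.

Step 14
Reactants: 23 C1 tiglate of natural configuration
Product: 25 C7 alcohol (hydroxyl outer; C6 now CH2), via B-alkyl-9-BBN adduct 24 (not isolated)
Conditions: 9-BBN, THF, 0 → 50 °C; then NaBO3·4H2O, H2O, rt
Reagents that add atoms: sodium perborate, [Na+].[Na+].O[B-]1(O)OO[B-](O)(O)OO1
Why: Hydroboration–oxidation; the borane can add only syn on the outer face of ring A, where C6 is screened by the cis tert-butoxy group on C5, so boron should go to C7. The conjugated ester double bonds react much more slowly with 9-BBN, and perborate oxidises with retention without attacking the esters.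

Step 15
Reactants: 25 C7 alcohol
Product: 26 C7 ketone (C5 tert-butyl ether; C14 silyl ether; C1 tiglate)
Conditions: Dess–Martin periodinane, CH2Cl2, rt
Reagents that add atoms: none
Why: Dess–Martin oxidation of the only free hydroxyl. The C7 ketone is tolerable now because C9 is a lactone carbon and no longer a ketone.

Step 16
Reactants: 26 C7 ketone
Product: 27 C7 ketone 5,14-diacetate (C1 tiglate)
Conditions: Ac2O, FeCl3 (10 mol%), CH2Cl2, 0 °C
Reagents that add atoms: acetic anhydride, CC(=O)OC(C)=O
Why: Lewis-acid acylative ether cleavage; the ether oxygen is acetylated and loses tert-butyl cation or the silyl group, so both ethers become acetates in one operation with retention at C5. It is placed here because neither an acid-labile exocyclic alkene nor a tertiary alcohol is present yet.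

Step 17
Reactants: 27 C7 ketone 5,14-diacetate
Product: 28 C7 exocyclic methylene compound (5,14-diacetate; C1 tiglate)
Conditions: Zn, CH2Br2, TiCl4, THF/CH2Cl2, 0 °C → rt
Reagents that add atoms: dibromomethane, BrCBr
Why: Lombardo methylenation; the non-basic reagent converts the ketone without β-elimination of the C5 acetate and leaves esters and the lactone untouched.

Step 18
Reactants: 28 C7 exocyclic methylene compound
Product: 30 target CNP0210373.1, via tertiary hydroperoxide 29 (not isolated)
Conditions: Co(acac)2 (20 mol%), PhSiH3, O2 (1 atm), iPrOH/THF, 0 °C → rt; then PPh3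
Reagents that add atoms: dioxygen, O=O
Why: Mukaiyama hydration; hydrogen-atom transfer to the CH2 terminus gives the tertiary C7 radical, which is trapped by O2 on the outer face, and the hydroperoxide is reduced by the phosphine. This puts the hydroxyl outside and the new methyl inside the cleft, the arrangement a methyl nucleophile adding to ketone 27 could not give. The unhindered 1,1-disubstituted alkene should react faster than the trisubstituted tiglate and the tetrasubstituted butenolide double bonds.

Compound list

1 | 7-tert-butoxynorbornadiene | CC(C)(C)OC1C2C=CC1C=C2 | starting material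
2 | exo-2-[bis(isopinocampheyl)boryl]-7-tert-butoxynorborn-5-ene (ether syn to C5=C6) | B([C@H]1C[C@H]2C[C@@H]([C@@H]1C)C2(C)C)([C@H]1C[C@H]2C[C@@H]([C@@H]1C)C2(C)C)[C@@H]1C[C@H]2C=C[C@@H]1[C@@H]2OC(C)(C)C | intermediate
3 | 7-tert-butoxybicyclo[2.2.1]hept-5-en-2-ol, hydroxyl exo, ether syn to C5=C6 | O[C@@H]1C[C@H]2C=C[C@@H]1[C@@H]2OC(C)(C)C | intermediate
4 | 7-tert-butoxybicyclo[2.2.1]hept-5-en-2-one, ether syn to C5=C6 | O=C1C[C@H]2C=C[C@@H]1[C@@H]2OC(C)(C)C | intermediate
5 | iodomethane | CI | starting material
6 | lithium enolate of 4 | [Li]OC1=C[C@H]2C=C[C@@H]1[C@@H]2OC(C)(C)C | intermediate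
7 | 7-tert-butoxy-3-exo-methylbicyclo[2.2.1]hept-5-en-2-one | O=C1[C@H](C)[C@H]2C=C[C@@H]1[C@@H]2OC(C)(C)C | intermediate
8 | methyl bromoacetate | COC(=O)CBr | starting material
9 | lithium enolate of 7 | [Li]OC1=C(C)[C@H]2C=C[C@@H]1[C@@H]2OC(C)(C)C | intermediate
10 | methyl 2-(7-tert-butoxy-3-methyl-2-oxobicyclo[2.2.1]hept-5-en-3-yl)acetate, arm exo, methyl endo, ether syn to C5=C6 | COC(=O)C[C@@]1(C)C(=O)[C@@H]2C=C[C@H]1[C@H]2OC(C)(C)C | intermediate
11 | methyl 2-(4-tert-butoxy-6-methyl-7-oxobicyclo[3.2.0]hept-2-en-6-yl)acetate, cis-fused, arm on the bottom face, methyl on top, ether outer | COC(=O)C[C@]2(C)[C@@H]3[C@@H](OC(C)(C)C)C=C[C@@H]3C2=O | intermediate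
12 | 2-(4-tert-butoxy-7-hydroxy-6-methylbicyclo[3.2.0]hept-2-en-6-yl)ethanol, C9 hydroxyl on the bottom face | OCC[C@]2(C)[C@@H]3[C@@H](OC(C)(C)C)C=C[C@@H]3[C@@H]2O | intermediate
13 | 2-(4-tert-butoxy-6-methyl-7-oxobicyclo[3.2.0]hept-2-en-6-yl)acetaldehyde | O=CC[C@]2(C)[C@@H]3[C@@H](OC(C)(C)C)C=C[C@@H]3C2=O | intermediate
14 | methyl 2-(hydroxymethyl)acrylate | C=C(CO)C(=O)OC | starting material
15 | methyl 2-[(tert-butyldimethylsilyloxy)methyl]acrylate | C=C(CO[Si](C)(C)C(C)(C)C)C(=O)OC | intermediate
16 | γ-keto ester from the Stetter reaction (C1 ketone, C12 epimers) | COC(=O)C(CO[Si](C)(C)C(C)(C)C)CC(=O)C[C@]2(C)[C@@H]3[C@@H](OC(C)(C)C)C=C[C@@H]3C2=O | intermediate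
17 | lithium C1=C13 enolate of 16 | COC(=O)C(CO[Si](C)(C)C(C)(C)C)C=C(O[Li])C[C@]2(C)[C@@H]3[C@@H](OC(C)(C)C)C=C[C@@H]3C2=O | intermediate
18 | lithium C9 aldolate (ring C closed, ester still open) | COC(=O)C(CO[Si](C)(C)C(C)(C)C)[C@H]1C(=O)C[C@]2(C)[C@@H]3[C@@H](OC(C)(C)C)C=C[C@@H]3[C@]12O[Li] | intermediate
19 | tetracyclic C1-keto γ-lactone, H13 inner, C12 epimers, C5 OtBu outer, C14 OTBS | O=C1C[C@]2(C)[C@@H]3[C@@H](OC(C)(C)C)C=C[C@@H]3[C@@]23OC(=O)C(CO[Si](C)(C)C(C)(C)C)[C@@H]13 | intermediate
20 | tetracyclic C1-oxo butenolide (C12=C13), C5 OtBu, C14 OTBS | O=C1C[C@]2(C)[C@@H]3[C@@H](OC(C)(C)C)C=C[C@@H]3[C@@]23OC(=O)C(CO[Si](C)(C)C(C)(C)C)=C13 | intermediate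
21 | C1-epimeric allylic alcohol (C1 hydroxyl inner), C5 OtBu, C14 OTBS | O[C@@H]1C[C@]2(C)[C@@H]3[C@@H](OC(C)(C)C)C=C[C@@H]3[C@@]23OC(=O)C(CO[Si](C)(C)C(C)(C)C)=C13 | intermediate
22 | tiglic acid, (E)-2-methylbut-2-enoic acid | C/C=C(\C)C(=O)O | starting material
23 | C1 tiglate of natural configuration (outer), C5 OtBu, C14 OTBS, C6=C7 | C/C=C(\C)C(=O)O[C@H]1C[C@]2(C)[C@@H]3[C@@H](OC(C)(C)C)C=C[C@@H]3[C@@]23OC(=O)C(CO[Si](C)(C)C(C)(C)C)=C13 | intermediate
24 | C7 B-alkyl-9-BBN adduct of 23, boron outer | C/C=C(\C)C(=O)O[C@H]1C[C@]2(C)[C@@H]3[C@@H](OC(C)(C)C)C[C@@H](B4C5CCCC4CCC5)[C@@H]3[C@@]23OC(=O)C(CO[Si](C)(C)C(C)(C)C)=C13 | intermediate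
25 | C7 secondary alcohol, hydroxyl outer | C/C=C(\C)C(=O)O[C@H]1C[C@]2(C)[C@@H]3[C@@H](OC(C)(C)C)C[C@@H](O)[C@@H]3[C@@]23OC(=O)C(CO[Si](C)(C)C(C)(C)C)=C13 | intermediate
26 | C7 ketone, C5 OtBu, C14 OTBS, C1 tiglate | C/C=C(\C)C(=O)O[C@H]1C[C@]2(C)[C@@H]3[C@@H](OC(C)(C)C)CC(=O)[C@@H]3[C@@]23OC(=O)C(CO[Si](C)(C)C(C)(C)C)=C13 | intermediate
27 | C7 ketone 5,14-diacetate, C1 tiglate | C/C=C(\C)C(=O)O[C@H]1C[C@]2(C)[C@@H]3[C@@H](OC(C)=O)CC(=O)[C@@H]3[C@@]23OC(=O)C(COC(C)=O)=C13 | intermediate
28 | C7 exocyclic methylene compound, 5,14-diacetate, C1 tiglate | C/C=C(\C)C(=O)O[C@H]1C[C@]2(C)[C@@H]3[C@@H](OC(C)=O)CC(=C)[C@@H]3[C@@]23OC(=O)C(COC(C)=O)=C13 | intermediate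
29 | C7 tertiary hydroperoxide, OOH outer, methyl inner | C/C=C(\C)C(=O)O[C@H]1C[C@]2(C)[C@@H]3[C@@H](OC(C)=O)C[C@@](C)(OO)[C@@H]3[C@@]23OC(=O)C(COC(C)=O)=C13 | intermediate
30 | CNP0210373.1 | C/C=C(\C)C(=O)O[C@H]1C[C@]2(C)[C@@H]3[C@@H](OC(C)=O)C[C@@](C)(O)[C@@H]3[C@@]23OC(=O)C(COC(C)=O)=C13 | target

Total step count: 18. Longest linear sequence: 17 steps (steps 1–7 and 9–18; step 8 prepares acrylate 15).

Least certain steps

Step 5 (key step). What may go wrong is α-cleavage on the quaternary side of the ketone followed by decarbonylation or hydrogen transfer, and secondary photolysis of the cyclobutanone (ketene loss, reversal), so that material is lost with increasing conversion. The fallback moves the construction of the quaternary centre behind the photoreaction. It sets out from ketone 4, whose α-carbon is unsubstituted, and irradiates it under the same conditions to the parent 4-tert-butoxybicyclo[3.2.0]hept-2-en-7-one F1. The kinetic enolate of F1 (LiN(iPr)2, –78 °C) is alkylated with 8 to the mono-alkylated cyclobutanone F2, and the enolate of F2 is then methylated with 5. Each electrophile enters on the convex top face, so the methyl introduced second pushes the acetate arm to the bottom face, and the sequence comes back to the route at 11.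

Step 11. What may go wrong is enolisation towards C2 only, slow removal of the inner hydrogen on C13, or over-oxidation, so that the ketone is recovered or degraded. The fallback sets out from 19 and makes the double bond from the lactone side. NaBH4 in MeOH reduces the C1 ketone from the outer face to the saturated inner alcohol F3. The alkoxide–lactone enolate dianion (LiN(iPr)2, 2.2 equiv, –78 °C) is selenenylated with PhSeBr on the lactone face away from ring C, giving the α-phenylselanyl lactone F4. Oxidation with H2O2 then triggers syn-elimination towards H13. This returns to the route at 21 and bypasses 20. Its own weak point is β-elimination of the silyloxy group from the lactone enolate, which is why it is not the first choice.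

Step 9. What may go wrong is slow conjugate addition to the α-substituted acrylate, so that self-condensation of the aldehyde or premature base-induced aldol chemistry takes over. The fallback replaces the polar acyl anion by an acyl radical and sets out from 11. Saponification (LiOH, THF/H2O) gives the carboxylic acid F5. PhSeSePh and Bu3P convert F5 into the Se-phenyl selenoester F6. (Me3Si)3SiH and AIBN in the presence of an excess of 15 then add the acyl radical to the acrylate terminus, which returns to the route at 16.

Step 10. What may go wrong is reversal of the aldol addition before lactonisation, Claisen-type attack of the C2 enolate on the ester, or β-elimination of the silyloxy group if the ester is deprotonated. The fallback generates the C13 enolate regiospecifically and under neutral conditions, setting out from 16. The kinetic enolate is silylated (LiN(SiMe3)2, Me3SiCl, –78 °C) to the silyl enol ether F7, and NBS gives the C13 bromo ketone F8. SmI2 in THF at –78 °C then effects a Reformatsky-type cyclisation onto the cyclobutanone. The chelated samarium aldolate lactonises on warming, which returns to the route at 19.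

Step 18. What may go wrong is competing hydrogen-atom transfer to the tiglate double bond, or trapping of the C7 radical on the wrong face. The fallback avoids radical hydration and sets out from 28. mCPBA epoxidises only the electron-rich exocyclic alkene, on its outer face, to the spiro-epoxide F9. LiI and AcOH in THF open F9 at the primary carbon to the iodohydrin F10. Bu3SnH and AIBN then reduce the C–I bond to the methyl group, which gives 30.

Further compounds

F1 | step 5 | 4-tert-butoxybicyclo[3.2.0]hept-2-en-7-one, cis-fused, ether outer | O=C1C[C@@H]2[C@@H](OC(C)(C)C)C=C[C@H]12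
F2 | step 5 | methyl 2-(4-tert-butoxy-7-oxobicyclo[3.2.0]hept-2-en-6-yl)acetate, arm on the top face | COC(=O)C[C@H]1[C@@H]2[C@@H](OC(C)(C)C)C=C[C@@H]2C1=O
F3 | step 11 | saturated lactone with inner C1 hydroxyl (C12 epimers) | O[C@@H]1C[C@]2(C)[C@@H]3[C@@H](OC(C)(C)C)C=C[C@@H]3[C@@]23OC(=O)C(CO[Si](C)(C)C(C)(C)C)[C@@H]13
F4 | step 11 | C12 phenylselanyl lactone, selenium syn to H13 | O[C@@H]1C[C@]2(C)[C@@H]3[C@@H](OC(C)(C)C)C=C[C@@H]3[C@@]23OC(=O)[C@](CO[Si](C)(C)C(C)(C)C)([Se]c4ccccc4)[C@@H]13
F5 | step 9 | 2-(4-tert-butoxy-6-methyl-7-oxobicyclo[3.2.0]hept-2-en-6-yl)acetic acid | OC(=O)C[C@]2(C)[C@@H]3[C@@H](OC(C)(C)C)C=C[C@@H]3C2=O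
F6 | step 9 | Se-phenyl selenoester of F5 | O=C(C[C@]2(C)[C@@H]3[C@@H](OC(C)(C)C)C=C[C@@H]3C2=O)[Se]c1ccccc1
F7 | step 10 | C1=C13 trimethylsilyl enol ether of 16 | COC(=O)C(CO[Si](C)(C)C(C)(C)C)C=C(O[Si](C)(C)C)C[C@]2(C)[C@@H]3[C@@H](OC(C)(C)C)C=C[C@@H]3C2=O
F8 | step 10 | C13 bromo derivative of 16 | COC(=O)C(CO[Si](C)(C)C(C)(C)C)C(Br)C(=O)C[C@]2(C)[C@@H]3[C@@H](OC(C)(C)C)C=C[C@@H]3C2=O
F9 | step 18 | C7 spiro-epoxide of 28, oxygen outer | C/C=C(\C)C(=O)O[C@H]1C[C@]2(C)[C@@H]3[C@@H](OC(C)=O)C[C@]4(CO4)[C@@H]3[C@@]23OC(=O)C(COC(C)=O)=C13
F10 | step 18 | C7 iodomethyl carbinol, hydroxyl outer | C/C=C(\C)C(=O)O[C@H]1C[C@]2(C)[C@@H]3[C@@H](OC(C)=O)C[C@@](CI)(O)[C@@H]3[C@@]23OC(=O)C(COC(C)=O)=C13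
A1 | alternative 1 | spiro-butenolide C13 enol triflate with C1 aldehyde on the C3 arm | O=CC[C@]1(C)[C@@H]2[C@@H](O[Si](C)(C)C(C)(C)C)C[C@@](C)(O[Si](CC)(CC)CC)[C@@H]2[C@@]13OC(=O)C(CO[Si](C)(C)C(C)(C)C)=C3OS(=O)(=O)C(F)(F)F
A2 | alternative 1 | tetracyclic C1 alcohol | O[C@H]1C[C@]2(C)[C@@H]3[C@@H](O[Si](C)(C)C(C)(C)C)C[C@@](C)(O[Si](CC)(CC)CC)[C@@H]3[C@@]23OC(=O)C(CO[Si](C)(C)C(C)(C)C)=C13
A3 | alternative 2 | C2 iodide with 3-methylcyclobutene, spiro-butenolide and C5 nitrile arm | CC(C)(C)[Si](C)(C)O[C@@H](CI)C1=C(COC(C)=O)C(=O)O[C@]12C(C)=C[C@@H]2[C@](C)(O[Si](C)(C)C)CC#N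
A4 | alternative 2 | tetracyclic C5 ketone | CC(C)(C)[Si](C)(C)O[C@H]1C[C@]2(C)[C@@H]3C(=O)C[C@@](C)(O[Si](C)(C)C)[C@@H]3[C@@]23OC(=O)C(COC(C)=O)=C13
A5 | alternative 3 | diquinane α-diazoketone | COC1=CC[C@]2(C)[C@H](CO[Si](C)(C)C(C)(C)C)C(=O)C(=[N+]=[N-])[C@]12O[Si](CC)(CC)CC
A6 | alternative 3 | ring C cyclobutane with cis C5 and C7 arms | COC1=CC[C@]2(C)[C@H](CO[Si](C)(C)C(C)(C)C)[C@H](C(=O)OC)[C@]12O[Si](CC)(CC)CC
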